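**Retrosynthetic overview**

1. The strategy rests on ring C (oxolane O–C9–C11–C12–C13): its ether oxygen bridges two fully substituted carbons, C9 (spiro to ring B) and C13 (spiro to ring D), so the C9–O–C13 ether is not closed by C–O substitution. O9 is attached to C13 while C13 still bears H (rhodium-carbenoid O–H insertion into the 9α-OH), and ring C is then closed at C12–C13 by 5-exo-tet alkylation of the C13 α-alkoxy ester dienolate with a C12 iodide.
2. Rings A/B with C5 and C10 come from (+)-sclareolide; O9 (α) and the 8α-methyl come from an 8-en-7-one by 8α,9α-epoxidation and SmI2 opening; C7 is a dioxolane during the enolate chemistry.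
3. Ring D: the C13 ester becomes C16H2–O and the C13 vinyl becomes C14–C15 (15,16-diol, lactol, then dehydration to the C14=C15 enol ether as the last step).
4. C6: the axial 6β-acetate is set by α-face epoxidation of the Δ6 enol acetate and a thermal 1,2-acyloxy shift with inversion.
5. Ring order: A/B (chiral pool) → C (key step) → D as lactol → D as dihydrofuran.

Key step: step 14

Remark: labdane numbering is used; centres that are formed as mixtures and later destroyed (the C13–H centre before ring closure, the carbinol of the diazo alcohol, the anomeric C15 of the lactol and its derivatives) are left undefined in the SMILES.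

**Route**

Step 1
Reactants: 1 (+)-sclareolide
Product: 2 methyl 13,14,15,16-tetranorlabd-8-en-12-oate
Conditions: conc. H2SO4, MeOH, reflux
Reagents that add atoms: methanol, CO
Why: Acid-mediated alkyl–oxygen cleavage of the tertiary lactone (E1) with Fischer esterification gives the olefinic esters, and prolonged acid equilibration should favour the tetrasubstituted Δ8(9) isomer (minor Δ7 and exocyclic isomers to be removed on AgNO3-impregnated silica), with C5 and C10 untouched.

Step 2
Reactants: 2 methyl 13,14,15,16-tetranorlabd-8-en-12-oate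
Product: 3 13,14,15,16-tetranorlabd-8-en-12-ol
Conditions: LiAlH4, THF, 0 °C
Reagents that add atoms: none
Why: Standard hydride reduction of an ester to the primary alcohol, the isolated tetrasubstituted alkene being inert.

Step 3
Reactants: 3 13,14,15,16-tetranorlabd-8-en-12-ol
Product: 4 12-(tert-butyldimethylsilyloxy)-13,14,15,16-tetranorlabd-8-ene
Conditions: TBSCl, imidazole, DMF, rt
Reagents that add atoms: tert-butyldimethylsilyl chloride, CC(C)(C)[Si](C)(C)Cl
Why: Silylation of the primary alcohol gives an ether that is inert to the chromium oxidant, alkaline peroxide, SmI2 and the rhodium carbenoid and that, unlike a halide, is not readily expelled from C12 under the basic epoxidation.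

Step 4
Reactants: 4 12-(tert-butyldimethylsilyloxy)-13,14,15,16-tetranorlabd-8-ene
Product: 5 12-(tert-butyldimethylsilyloxy)-13,14,15,16-tetranorlabd-8-en-7-one
Conditions: CrO3, 3,5-dimethylpyrazole, CH2Cl2, −20 °C
Reagents that add atoms: chromium trioxide, O=[Cr](=O)=O
Why: Allylic oxidation with the CrO3–3,5-dimethylpyrazole complex should convert the ring methylene C7, whose axial C–H is aligned with the C8=C9 π bond, into the conjugated ketone in preference to the exocyclic C11 and C17 positions.

Step 5
Reactants: 5 12-(tert-butyldimethylsilyloxy)-13,14,15,16-tetranorlabd-8-en-7-one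
Product: 6 12-(tert-butyldimethylsilyloxy)-8α,9α-epoxy-13,14,15,16-tetranorlabdan-7-one
Conditions: 30% H2O2, NaOH, MeOH, 0 °C to rt
Reagents that add atoms: hydrogen peroxide, OO
Why: Weitz–Scheffer nucleophilic epoxidation, in which hydroperoxide adds axially to C9 from the α face opposite the C10 β-methyl and the enolate closes onto the O–O bond on the same face, sets the α-oxygen at C9 (and C8).

Step 6
Reactants: 6 12-(tert-butyldimethylsilyloxy)-8α,9α-epoxy-13,14,15,16-tetranorlabdan-7-one
Product: 7 12-(tert-butyldimethylsilyloxy)-9α-hydroxy-13,14,15,16-tetranorlabdan-7-one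
Conditions: SmI2, THF/MeOH, −90 °C; pH 7 buffer
Reagents that add atoms: none
Why: SmI2 reduction of an α,β-epoxy ketone cleaves the Cα–O bond (C8–O) and keeps C9–O, so the 9α-hydroxyl is retained, and protonation at C8 (with equilibration through the ketone if needed) should give the equatorial 8α-methyl because the axial epimer suffers a syn-axial clash with the C10 methyl.

Step 7
Reactants: 7 12-(tert-butyldimethylsilyloxy)-9α-hydroxy-13,14,15,16-tetranorlabdan-7-one
Product: 8 12-(tert-butyldimethylsilyloxy)-7,7-ethylenedioxy-13,14,15,16-tetranorlabdan-9α-ol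
Conditions: TMSOCH2CH2OTMS, TMSOTf (cat.), CH2Cl2, −78 to −20 °C; pyridine, then K2CO3, MeOH
Reagents that add atoms: 1,2-bis(trimethylsilyloxy)ethane, C[Si](C)(C)OCCO[Si](C)(C)C
Why: Noyori ketalisation under aprotic low-temperature conditions masks C7 without the acid-promoted loss of the tertiary β-hydroxyl that a protic ketalisation would risk, and the basic methanolic work-up leaves the 9-OH free.

Step 8
Reactants: 9 methyl acetoacetate
Product: 10 methyl 2-diazo-3-oxobutanoate
Conditions: 4-acetamidobenzenesulfonyl azide, Et3N, MeCN, 0 °C to rt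
Reagents that add atoms: 4-acetamidobenzenesulfonyl azide, CC(=O)Nc1ccc(cc1)S(=O)(=O)N=[N+]=[N-]
Why: Regitz diazo transfer to the active methylene of a β-keto ester.

Step 9
Reactants: 10 methyl 2-diazo-3-oxobutanoate
Product: 11 methyl 2-diazo-3-hydroxybutanoate (racemic)
Conditions: NaBH4, MeOH, 0 °C
Reagents that add atoms: none
Why: Chemoselective borohydride reduction of the ketone leaves the diazo ester intact, and the racemic carbinol centre is destroyed in the next step.

Step 10
Reactants: 11 methyl 2-diazo-3-hydroxybutanoate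
Product: 12 methyl 2-diazobut-3-enoate
Conditions: POCl3, Et3N, CH2Cl2, 0 °C; cold solution used at once
Reagents that add atoms: none
Why: Phosphoryl chloride activates the hydroxyl and triethylamine effects β-elimination to the vinyldiazoacetate, which is kept cold and used immediately because it slowly electrocyclises to a pyrazole.

Step 11
Reactants: 8 12-(tert-butyldimethylsilyloxy)-7,7-ethylenedioxy-13,14,15,16-tetranorlabdan-9α-ol; 12 methyl 2-diazobut-3-enoate
Product: 13 methyl 2-{[12-(tert-butyldimethylsilyloxy)-7,7-ethylenedioxy-13,14,15,16-tetranorlabdan-9α-yl]oxy}but-3-enoate (both C13–H epimers)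
Conditions: Rh2(OAc)4 (2 mol%), CH2Cl2/hexane, rt, slow addition of 12 (3 equiv)
Reagents that add atoms: none
Why: Rhodium-carbenoid O–H insertion (oxonium ylide, then proton transfer) forms the C13–O bond at the hindered axial tertiary 9α-hydroxyl where SN2 etherification is not an option, Rh2(OAc)4 in a weakly polar medium with slow addition favouring attack at the carbenoid carbon over the vinylogous terminus, and the new C13–H centre is formed as a mixture that does not matter because it is planarised in step 14.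

Step 12
Reactants: 13 methyl 2-{[12-(tert-butyldimethylsilyloxy)-7,7-ethylenedioxy-13,14,15,16-tetranorlabdan-9α-yl]oxy}but-3-enoate
Product: 14 methyl 2-[(7,7-ethylenedioxy-12-hydroxy-13,14,15,16-tetranorlabdan-9α-yl)oxy]but-3-enoate
Conditions: HF·pyridine, pyridine, THF, 0 °C to rt
Reagents that add atoms: none
Why: Buffered fluoride cleavage of the primary silyl ether, which the dioxolane and the β,γ-unsaturated ester should tolerate.

Step 13
Reactants: 14 methyl 2-[(7,7-ethylenedioxy-12-hydroxy-13,14,15,16-tetranorlabdan-9α-yl)oxy]but-3-enoate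
Product: 15 methyl 2-[(7,7-ethylenedioxy-12-iodo-13,14,15,16-tetranorlabdan-9α-yl)oxy]but-3-enoate
Conditions: I2, PPh3, imidazole, CH2Cl2, 0 °C to rt
Reagents that add atoms: iodine, II
Why: Appel-type iodination of the primary alcohol (SN2 at C12) under near-neutral conditions that should not isomerise the β,γ-unsaturated ester.

Step 14
Reactants: 15 methyl 2-[(7,7-ethylenedioxy-12-iodo-13,14,15,16-tetranorlabdan-9α-yl)oxy]but-3-enoate
Product: 17 methyl (13R)-7,7-ethylenedioxy-9α,13-epoxylabd-14-en-16-oate, via lithium dienolate 16 (not isolated)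
Conditions: LiN(iPr)2 (1.1 equiv), THF, −78 °C, then slowly to 0 °C
Reagents that add atoms: none
Why: LiN(iPr)2 removes the acidic C13–H (α to the ester, allylic and α to oxygen) to give the planar lithium dienolate 16, which on warming displaces iodide at C12 through its α-carbon in an intramolecular SN2 reaction, the known ester enolate alkylation route to 2-substituted oxolanes. Ring C (O, C9, C11, C12, C13) closes 5-exo-tet, whereas reaction through the γ-carbon or through oxygen would need a seven-membered ring, so the α-carbon should react. C13 becomes quaternary and is the only new stereocentre; both C13–H epimers of 15 give the same dienolate, so its configuration is decided only by which of the two in-plane groups (ester terminus or vinyl) lies on the C8 flank of the forming ring. The required (13R) arrangement has the ester on the C8 side and the vinyl on the C10 side, and it is expected to be favoured because the enolate lithium can bridge to the axial α-oxygen of the C7 dioxolane, which sits 1,3-diaxial to O9 on the C8 flank, while the slimmer vinyl group turns toward the quaternary C10 flank. The reaction is therefore run in THF without strongly coordinating co-solvents, and the same C7 ketal removes the C8 enolisation that would expel O9 by β-elimination.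

Step 15
Reactants: 17 methyl (13R)-7,7-ethylenedioxy-9α,13-epoxylabd-14-en-16-oate
Product: 18 (13R)-7,7-ethylenedioxy-9α,13-epoxylabd-14-en-16-ol
Conditions: LiAlH4, THF, 0 °C
Reagents that add atoms: none
Why: Hydride reduction of the hindered ester gives the neopentyl-type C16 alcohol, the ketal, ring C and the vinyl group being inert to LiAlH4.

Step 16
Reactants: 18 (13R)-7,7-ethylenedioxy-9α,13-epoxylabd-14-en-16-ol
Product: 20 7,7-ethylenedioxy-9α,13-epoxylabdane-15,16-diol, via bisborane adduct 19 (not isolated)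
Conditions: 9-BBN (3 equiv), THF, 0 °C to rt; then NaOH, 30% H2O2, 0 °C
Reagents that add atoms: hydrogen peroxide, OO
Why: Anti-Markovnikov hydroboration of the monosubstituted alkene with bulky 9-BBN (boron to terminal C15) and oxidation with retention gives the primary C15 alcohol, one further equivalent of borane being consumed by the free hydroxyl and released on work-up.

Step 17
Reactants: 20 7,7-ethylenedioxy-9α,13-epoxylabdane-15,16-diol
Product: 21 7,7-ethylenedioxy-9α,13:15,16-diepoxylabdan-15-ol (lactol; both C15 epimers)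
Conditions: IBX (1.1 equiv), DMSO, rt
Reagents that add atoms: none
Why: IBX in DMSO oxidises 1,4-diols to γ-lactols without going on to the lactone, and the unhindered C15 carbinol should react before the neopentyl C16 carbinol, which then closes ring D as the hemiacetal.

Step 18
Reactants: 21 7,7-ethylenedioxy-9α,13:15,16-diepoxylabdan-15-ol
Product: 22 15-hydroxy-9α,13:15,16-diepoxylabdan-7-one
Conditions: 1 M HCl, THF, rt
Reagents that add atoms: water, O
Why: Mild acid hydrolysis of the dioxolane releases the C7 ketone while the cyclic hemiacetal survives, and C8 stays as the favoured equatorial methyl epimer.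

Step 19
Reactants: 22 15-hydroxy-9α,13:15,16-diepoxylabdan-7-one
Product: 23 15-methoxy-9α,13:15,16-diepoxylabdan-7-one
Conditions: MeOH, PPTS (cat.), rt
Reagents that add atoms: methanol, CO
Why: Fischer-type acetalisation turns the hemiacetal into a methyl acetal that is inert to the base and oxidant of the next steps, while the hindered ketone should not form a dimethyl ketal without a dehydrating agent.

Step 20
Reactants: 23 15-methoxy-9α,13:15,16-diepoxylabdan-7-one
Product: 25 15-methoxy-9α,13:15,16-diepoxylabd-6-en-7-yl acetate, via potassium enolate 24 (not isolated)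
Conditions: KN(SiMe3)2, THF, −78 °C; then Ac2O, −78 to 0 °C
Reagents that add atoms: acetic anhydride, CC(=O)OC(C)=O
Why: Kinetic deprotonation with a bulky amide at −78 °C should take a proton from the C6 methylene in preference to the tertiary C8–H (whose enolate would eject O9), and the potassium enolate is O-acylated by acetic anhydride to give the Δ6 enol acetate.

Step 21
Reactants: 25 15-methoxy-9α,13:15,16-diepoxylabd-6-en-7-yl acetate
Product: 27 6β-acetoxy-15-methoxy-9α,13:15,16-diepoxylabdan-7-one, via enol acetate epoxide 26 (not isolated)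
Conditions: dimethyldioxirane, acetone, 0 °C; evaporate; toluene, 110 °C
Reagents that add atoms: dimethyldioxirane, CC1(C)OO1
Why: Neutral dimethyldioxirane should epoxidise the enol acetate from the α face (the β face of C6 is screened by the syn-axial C10 and C4 β-methyls) to give the 6α,7α-epoxy 7β-acetate 26, and the thermal enol ester epoxide rearrangement then moves the acyloxy group from C7 to C6 intramolecularly with inversion at C6, placing the axial 6β-acetate on the hindered face while the epoxide oxygen becomes the C7 carbonyl.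

Step 22
Reactants: 27 6β-acetoxy-15-methoxy-9α,13:15,16-diepoxylabdan-7-one
Product: 28 6β-acetoxy-15-hydroxy-9α,13:15,16-diepoxylabdan-7-one
Conditions: AcOH/THF/H2O, 40 °C
Reagents that add atoms: water, O
Why: Mild aqueous acid hydrolyses the cyclic methyl acetal to the hemiacetal without cleaving the hindered secondary acetate or epimerising C6, whose remaining hydrogen is equatorial and poorly aligned for enolisation.

Step 23
Reactants: 28 6β-acetoxy-15-hydroxy-9α,13:15,16-diepoxylabdan-7-one
Product: 30 (13R)-6β-acetoxy-9α,13:15,16-diepoxylabd-14-en-7-one (target), via lactol mesylate 29 (not isolated)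
Conditions: MsCl, Et3N, CH2Cl2, −20 °C to rt
Reagents that add atoms: none
Why: Mesylation of the hemiacetal hydroxyl and amine-promoted elimination (the only β-hydrogens are on C14, C13 being quaternary) should give the C14=C15 enol ether of ring D under cold basic conditions that the β-alkoxy α-acetoxy ketone tolerates.

**Compound list**

1 | (+)-sclareolide | C[C@]12CCCC([C@@H]1CC[C@@]3([C@@H]2CC(=O)O3)C)(C)C | starting material
2 | methyl 13,14,15,16-tetranorlabd-8-en-12-oate | C1CC(C)=C(CC(=O)OC)[C@@]2(C)CCCC(C)(C)[C@H]12 | intermediate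
3 | 13,14,15,16-tetranorlabd-8-en-12-ol | C1CC(C)=C(CCO)[C@@]2(C)CCCC(C)(C)[C@H]12 | intermediate
4 | 12-(tert-butyldimethylsilyloxy)-13,14,15,16-tetranorlabd-8-ene | C1CC(C)=C(CCO[Si](C)(C)C(C)(C)C)[C@@]2(C)CCCC(C)(C)[C@H]12 | intermediate
5 | 12-(tert-butyldimethylsilyloxy)-13,14,15,16-tetranorlabd-8-en-7-one | C1C(=O)C(C)=C(CCO[Si](C)(C)C(C)(C)C)[C@@]2(C)CCCC(C)(C)[C@H]12 | intermediate
6 | 12-(tert-butyldimethylsilyloxy)-8α,9α-epoxy-13,14,15,16-tetranorlabdan-7-one | C1C(=O)[C@@]3(C)O[C@@]3(CCO[Si](C)(C)C(C)(C)C)[C@@]2(C)CCCC(C)(C)[C@H]12 | intermediate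
7 | 12-(tert-butyldimethylsilyloxy)-9α-hydroxy-13,14,15,16-tetranorlabdan-7-one (8α-methyl) | C1C(=O)[C@@H](C)[C@](O)(CCO[Si](C)(C)C(C)(C)C)[C@@]2(C)CCCC(C)(C)[C@H]12 | intermediate
8 | 12-(tert-butyldimethylsilyloxy)-7,7-ethylenedioxy-13,14,15,16-tetranorlabdan-9α-ol | C1C3(OCCO3)[C@@H](C)[C@](O)(CCO[Si](C)(C)C(C)(C)C)[C@@]2(C)CCCC(C)(C)[C@H]12 | intermediate
9 | methyl acetoacetate | COC(=O)CC(C)=O | starting material
10 | methyl 2-diazo-3-oxobutanoate | COC(=O)C(=[N+]=[N-])C(C)=O | intermediate
11 | methyl 2-diazo-3-hydroxybutanoate (racemic) | COC(=O)C(=[N+]=[N-])C(C)O | intermediate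
12 | methyl 2-diazobut-3-enoate | COC(=O)C(=[N+]=[N-])C=C | intermediate
13 | methyl 2-{[12-(tert-butyldimethylsilyloxy)-7,7-ethylenedioxy-13,14,15,16-tetranorlabdan-9α-yl]oxy}but-3-enoate (both C13–H epimers) | C1C3(OCCO3)[C@@H](C)[C@](OC(C=C)C(=O)OC)(CCO[Si](C)(C)C(C)(C)C)[C@@]2(C)CCCC(C)(C)[C@H]12 | intermediate
14 | methyl 2-[(7,7-ethylenedioxy-12-hydroxy-13,14,15,16-tetranorlabdan-9α-yl)oxy]but-3-enoate (both C13–H epimers) | C1C3(OCCO3)[C@@H](C)[C@](OC(C=C)C(=O)OC)(CCO)[C@@]2(C)CCCC(C)(C)[C@H]12 | intermediate
15 | methyl 2-[(7,7-ethylenedioxy-12-iodo-13,14,15,16-tetranorlabdan-9α-yl)oxy]but-3-enoate (both C13–H epimers; key-step precursor) | C1C3(OCCO3)[C@@H](C)[C@](OC(C=C)C(=O)OC)(CCI)[C@@]2(C)CCCC(C)(C)[C@H]12 | intermediate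
16 | lithium dienolate of 15 (not isolated) | C1C3(OCCO3)[C@@H](C)[C@](OC(C=C)=C([O-])OC)(CCI)[C@@]2(C)CCCC(C)(C)[C@H]12.[Li+] | intermediate
17 | methyl (13R)-7,7-ethylenedioxy-9α,13-epoxylabd-14-en-16-oate (key-step product) | C1C3(OCCO3)[C@@H](C)[C@]2(CC[C@](C(=O)OC)(C=C)O2)[C@@]2(C)CCCC(C)(C)[C@H]12 | intermediate
18 | (13R)-7,7-ethylenedioxy-9α,13-epoxylabd-14-en-16-ol | C1C3(OCCO3)[C@@H](C)[C@]2(CC[C@](CO)(C=C)O2)[C@@]2(C)CCCC(C)(C)[C@H]12 | intermediate
19 | bis(9-borabicyclo[3.3.1]nonan-9-yl) adduct of 18 (C15–B and C16–O–B; not isolated) | C1C3(OCCO3)[C@@H](C)[C@]2(CC[C@](COB4C5CCCC4CCC5)(CCB6C7CCCC6CCC7)O2)[C@@]2(C)CCCC(C)(C)[C@H]12 | intermediate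
20 | 7,7-ethylenedioxy-9α,13-epoxylabdane-15,16-diol | C1C3(OCCO3)[C@@H](C)[C@]2(CC[C@](CO)(CCO)O2)[C@@]2(C)CCCC(C)(C)[C@H]12 | intermediate
21 | 7,7-ethylenedioxy-9α,13:15,16-diepoxylabdan-15-ol (lactol, C15 epimers) | C1C3(OCCO3)[C@@H](C)[C@]2(CC[C@]4(CC(O)OC4)O2)[C@@]2(C)CCCC(C)(C)[C@H]12 | intermediate
22 | 15-hydroxy-9α,13:15,16-diepoxylabdan-7-one (C15 epimers) | C1C(=O)[C@@H](C)[C@]2(CC[C@]4(CC(O)OC4)O2)[C@@]2(C)CCCC(C)(C)[C@H]12 | intermediate
23 | 15-methoxy-9α,13:15,16-diepoxylabdan-7-one (C15 epimers) | C1C(=O)[C@@H](C)[C@]2(CC[C@]4(CC(OC)OC4)O2)[C@@]2(C)CCCC(C)(C)[C@H]12 | intermediate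
24 | potassium Δ6-enolate of 23 (not isolated) | C1=C([O-])[C@@H](C)[C@]2(CC[C@]4(CC(OC)OC4)O2)[C@@]2(C)CCCC(C)(C)[C@H]12.[K+] | intermediate
25 | 15-methoxy-9α,13:15,16-diepoxylabd-6-en-7-yl acetate | C1=C(OC(C)=O)[C@@H](C)[C@]2(CC[C@]4(CC(OC)OC4)O2)[C@@]2(C)CCCC(C)(C)[C@H]12 | intermediate
26 | 6α,7α-epoxy-15-methoxy-9α,13:15,16-diepoxylabdan-7β-yl acetate (not isolated) | [C@@H]15O[C@@]5(OC(C)=O)[C@@H](C)[C@]2(CC[C@]4(CC(OC)OC4)O2)[C@@]2(C)CCCC(C)(C)[C@H]12 | intermediate
27 | 6β-acetoxy-15-methoxy-9α,13:15,16-diepoxylabdan-7-one | CC(=O)O[C@@H]1C(=O)[C@@H](C)[C@]2(CC[C@]4(CC(OC)OC4)O2)[C@@]2(C)CCCC(C)(C)[C@H]12 | intermediate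
28 | 6β-acetoxy-15-hydroxy-9α,13:15,16-diepoxylabdan-7-one | CC(=O)O[C@@H]1C(=O)[C@@H](C)[C@]2(CC[C@]4(CC(O)OC4)O2)[C@@]2(C)CCCC(C)(C)[C@H]12 | intermediate
29 | 15-O-methanesulfonate of 28 (not isolated) | CC(=O)O[C@@H]1C(=O)[C@@H](C)[C@]2(CC[C@]4(CC(OS(C)(=O)=O)OC4)O2)[C@@]2(C)CCCC(C)(C)[C@H]12 | intermediate
30 | (13R)-6β-acetoxy-9α,13:15,16-diepoxylabd-14-en-7-one (CNP0224709.1) | CC(=O)O[C@@H]1C(=O)[C@@H](C)[C@]2(CC[C@]3(C=COC3)O2)[C@@]2(C)CCCC(C)(C)[C@H]12 | target

**Step count**

Total: 23 steps (20 on the main line, 3 for diazo reagent 12). Longest linear sequence: 20 steps (steps 1–7 and 11–23).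

**Steps most likely to fail**

Step 14 (facial selection at C13). The two flanks of spiro C9 differ little in bulk, so the dienolate may close with poor facial selectivity and give much of the C13 epimer, which cannot be corrected by equilibration at a quaternary centre. The fallback sets out from 15 and comes back at 22. The same cyclisation of 15 would deliver the C13 epimer, methyl (13S)-7,7-ethylenedioxy-9α,13-epoxylabd-14-en-16-oate F1, which is used with the roles of its two C13 substituents exchanged. Ozonolysis of the vinyl group with NaBH4 work-up gives the 13-hydroxymethyl ester F2, whose new carbinol carbon becomes C16. TBSCl/imidazole gives the silyl ether F3, and iBu2AlH at −78 °C gives the aldehyde F4. Wittig methoxymethylenation with Ph3P=CHOMe gives the methyl enol ether F5, in which the former ester carbon is C14 and the new carbon is C15. Aqueous HCl in THF then hydrolyses the enol ether, the silyl ether and the dioxolane together, and the liberated C15 aldehyde closes onto the C16 hydroxyl to give lactol ketone 22.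

Step 11 (site and rate of carbenoid attack). The bulky tertiary 9α-hydroxyl may react slowly, so that the vinylcarbenoid is consumed by attack at its vinylogous terminus, by dimerisation or by cyclisation of 12. The fallback sets out from 8 and comes back at 13, and it builds the vinyl group only after the C–O bond is in place. Trimethyl 2-diazophosphonoacetate F6 (from trimethyl phosphonoacetate by diazo transfer) is an acceptor/acceptor diazo compound with no vinylogous site. With Rh2(OAc)4 in toluene at 80 °C it should insert into the 9α-OH of 8 to give the α-alkoxy phosphonoacetate F7. Horner–Wadsworth–Emmons reaction with acetaldehyde (LiN(SiMe3)2, THF) gives the 2-alkoxybut-2-enoate F8. γ-Deprotonation with LiN(iPr)2 at −78 °C and kinetic α-protonation with AcOH at −78 °C deconjugates F8 to 13.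

Step 21 (course of the acyloxy shift). Epoxidation on the β face, or an acid-catalysed rearrangement that keeps the epoxide oxygen on C6, would give the 6α-acetate, and the two syn-axial methyls may block the shift to the β face. The fallback sets out from 23 and comes back at 28, and it inverts C6 by oxidation and reduction with hydride delivered from the open α face. Enolate 24 with 2-(phenylsulfonyl)-3-phenyloxaziridine gives the 6α-hydroxy ketone F9. MeOH, HC(OMe)3 and camphorsulfonic acid give the dimethyl ketal F10, and Dess–Martin periodinane gives the α-keto ketal F11. NaBH4 should attack C6 from the α face, the β face being closed by the C10 and C4 β-methyls, to give the axial 6β-alcohol F12. Ac2O/DMAP gives the acetate F13, and AcOH/THF/H2O cleaves the dimethyl ketal and the methyl acetal to give 28.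

**Further compounds**

F1 | step 14 | methyl (13S)-7,7-ethylenedioxy-9α,13-epoxylabd-14-en-16-oate (C13 epimer of 17) | C1C3(OCCO3)[C@@H](C)[C@]2(CC[C@@](C(=O)OC)(C=C)O2)[C@@]2(C)CCCC(C)(C)[C@H]12
F2 | step 14 | 13-hydroxymethyl ester from ozonolysis and reduction of F1 | C1C3(OCCO3)[C@@H](C)[C@]2(CC[C@@](C(=O)OC)(CO)O2)[C@@]2(C)CCCC(C)(C)[C@H]12
F3 | step 14 | tert-butyldimethylsilyl ether of F2 | C1C3(OCCO3)[C@@H](C)[C@]2(CC[C@@](C(=O)OC)(CO[Si](C)(C)C(C)(C)C)O2)[C@@]2(C)CCCC(C)(C)[C@H]12
F4 | step 14 | aldehyde from reduction of the ester of F3 | C1C3(OCCO3)[C@@H](C)[C@]2(CC[C@@](C=O)(CO[Si](C)(C)C(C)(C)C)O2)[C@@]2(C)CCCC(C)(C)[C@H]12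
F5 | step 14 | methyl enol ether from methoxymethylenation of F4 | C1C3(OCCO3)[C@@H](C)[C@]2(CC[C@@](C=COC)(CO[Si](C)(C)C(C)(C)C)O2)[C@@]2(C)CCCC(C)(C)[C@H]12
F6 | step 11 | trimethyl 2-diazophosphonoacetate | COC(=O)C(=[N+]=[N-])P(=O)(OC)OC
F7 | step 11 | methyl 2-{[12-(tert-butyldimethylsilyloxy)-7,7-ethylenedioxy-13,14,15,16-tetranorlabdan-9α-yl]oxy}-2-(dimethoxyphosphoryl)acetate | C1C3(OCCO3)[C@@H](C)[C@](OC(C(=O)OC)P(=O)(OC)OC)(CCO[Si](C)(C)C(C)(C)C)[C@@]2(C)CCCC(C)(C)[C@H]12
F8 | step 11 | methyl 2-{[12-(tert-butyldimethylsilyloxy)-7,7-ethylenedioxy-13,14,15,16-tetranorlabdan-9α-yl]oxy}but-2-enoate (E/Z) | C1C3(OCCO3)[C@@H](C)[C@](OC(=CC)C(=O)OC)(CCO[Si](C)(C)C(C)(C)C)[C@@]2(C)CCCC(C)(C)[C@H]12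
F9 | step 21 | 6α-hydroxy-15-methoxy-9α,13:15,16-diepoxylabdan-7-one | O[C@H]1C(=O)[C@@H](C)[C@]2(CC[C@]4(CC(OC)OC4)O2)[C@@]2(C)CCCC(C)(C)[C@H]12
F10 | step 21 | 7,7,15-trimethoxy-9α,13:15,16-diepoxylabdan-6α-ol | O[C@H]1C(OC)(OC)[C@@H](C)[C@]2(CC[C@]4(CC(OC)OC4)O2)[C@@]2(C)CCCC(C)(C)[C@H]12
F11 | step 21 | 7,7,15-trimethoxy-9α,13:15,16-diepoxylabdan-6-one | O=C1C(OC)(OC)[C@@H](C)[C@]2(CC[C@]4(CC(OC)OC4)O2)[C@@]2(C)CCCC(C)(C)[C@H]12
F12 | step 21 | 7,7,15-trimethoxy-9α,13:15,16-diepoxylabdan-6β-ol | O[C@@H]1C(OC)(OC)[C@@H](C)[C@]2(CC[C@]4(CC(OC)OC4)O2)[C@@]2(C)CCCC(C)(C)[C@H]12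
F13 | step 21 | 7,7,15-trimethoxy-9α,13:15,16-diepoxylabdan-6β-yl acetate | CC(=O)O[C@@H]1C(OC)(OC)[C@@H](C)[C@]2(CC[C@]4(CC(OC)OC4)O2)[C@@]2(C)CCCC(C)(C)[C@H]12
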